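The data are calculated with constants of no real substance; the scatter is artificial.

Slowing was what I saw first. Sunday's run made 45.0% of product by 1.33 h but 52.0% by 3.00 h, with substrate and reagent both still present.

| flask | left-handed substrate | right-handed substrate | reagent | free catalyst | impurity | remark | time |
|---|---|---|---|---|---|---|---|
| Wednesday's | 12 mM | 12 mM | 1.1 equiv | 0.5 mol% | 21 µM | run made earlier |  |
| Sunday's | 12 mM | 12 mM | 4.4 equiv | 0.5 mol% | 21 µM | run made earlier |  |
| Saturday's | 12 mM | 12 mM | 2.2 equiv | 0.5 mol% | 10 µM | run made earlier |  |
| flask | 12 mM | 12 mM | 2.20 equiv | 0.5 mol% | 21 µM |  | 2.5 h |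

| run | time / h | left-handed product / % | right-handed product / % |
|---|---|---|---|
| Wednesday's | 0.417 | 1 | 1 |
| Wednesday's | 0.833 | 9 | 3 |
| Wednesday's | 1.33 | 9 | 5 |
| Wednesday's | 1.50 | 8 | 4 |
| Wednesday's | 2.00 | 9 | 6 |
| Wednesday's | 2.50 | 12 | 8 |
| Wednesday's | 3.00 | 13 | 7 |
| Sunday's | 0.167 | 9 | 8 |
| Sunday's | 0.500 | 20 | 13 |
| Sunday's | 0.833 | 27 | 13 |
| Sunday's | 1.33 | 30 | 15 |
| Sunday's | 2.00 | 32 | 15 |
| Sunday's | 2.50 | 36 | 18 |
| Sunday's | 3.00 | 34 | 18 |
| Saturday's | 0.250 | 8 | 2 |
| Saturday's | 0.833 | 15 | 8 |
| Saturday's | 1.33 | 16 | 12 |
| Saturday's | 2.00 | 17 | 16 |
| Saturday's | 3.00 | 23 | 13 |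

(each reading ± 2 percentage points)

* excess of left-handed product over right-handed product in the product at 15 min
* excess of left-handed product over right-handed product in the product at 2.5 h
* part of the left-handed substrate and right-handed substrate charged together that has reacted at 2.5 h

- free catalyst is single-handed; left-handed substrate and right-handed substrate are mirror images of each other, charged as a racemate, each of them at the stated concentration
- an excess is the difference of the two amounts in percent of their sum
- an excess is below zero if the other one leads

I worked with what was left, not with what was made.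

1. I assumed that the rate followed [substrates][reagent][free catalyst], with [free catalyst] falling independently of the reagent. Let x be the fraction of both substrates left, and y the fraction of reagent left. The integrated second-order law then gives a dose D = ln(x/y) / ([substrates] − [reagent]), with both brackets taken as charged.

2. Wednesday's run had made 20.0% at 2.50 h, so its dose was 0.0212 /mM.

3. Sunday's run had made 54.0% at 2.50 h. Its dose, the rate constant times the free catalyst integrated over time up to that moment, was 0.0172 /mM.

4. The flask shares its catalyst and impurity charges with both runs, so I gave it the same dose. The mean dose, 0.0192 /mM, gave 34.1% reacted.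

5. The weak link was Wednesday's run. Its total was smaller than Sunday's, so the scatter of 2 percentage points weighed more on it. I dropped it, and Sunday's dose gave 31.7%. I committed to that and reckoned no excess.

The forecast said excesses of 25% at 15 min and 28% at 2.5 h, and 33% reacted at 2.5 h, a conversion above my 31.7%, on the ground that “Total conversion levels off and scales with reagent”.

The flask gave excesses of 27.3% at 15 min and 27.1% at 2.5 h, and 30.8% reacted at 2.5 h, so all three forecast values held within the tolerance.

    reagent + free catalyst + left-handed substrate → free catalyst + left-handed product (k = 16000 /M²/min)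
    reagent + free catalyst + right-handed substrate → free catalyst + right-handed product (k = 8900 /M²/min)
    left-handed substrate ⇌ right-handed substrate (k = 0.0260 /min)
    free catalyst + impurity → spent catalyst A (k = 55000 /M/min)
    2 free catalyst → spent catalyst B (k = 920 /M/min)

The forecast's 33% was for 2.20 equiv of reagent. A neighbouring flask matched the flask except for 5.50 equiv of reagent. Sunday's dose, put through the same reckoning, gave 62.4% reacted. That neighbouring flask gave 60.9%.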